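The pyran ring of the chromene is cut at C3=C4 and at O1–C2, which exploits the ortho relationship of O1 (on C8a) and C4 (on C4a) of the benzo ring and the stereocentre-free gem-dimethyl C2. In one operation an amine-catalysed Petasis condensation of a salicylaldehyde (5-acetyl-2-hydroxy-4-methoxybenzaldehyde) with 2-methylprop-1-enylboronic acid joins C4 to C3, and the vinyl ortho-quinone methide so formed closes O1–C2 by oxa-6π electrocyclisation, giving encecalin. CBS reduction sets the (S)-carbinol; a stereoretentive copper-catalysed O-vinylation with a (Z)-vinyl iodide from anti-carbomagnesiation of propargyl alcohol installs the (Z)-enol ether, and fluoride unveils the diol.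

Key step: step 2

Remark: the SMILES is read as the (S)-configured benzylic ether carrying a (Z)-enol ether, in which the ether oxygen is cis to CH2OH and trans to the aryl ring.

Step 1
Reactants: 1 1-(4-hydroxy-2-methoxyphenyl)ethan-1-one
Product: 2 5-acetyl-2-hydroxy-4-methoxybenzaldehyde
Conditions: MgCl2, Et3N, (CH2O)n, MeCN, reflux; then 1 M HCl
Reagents that add atoms: paraformaldehyde (as formaldehyde), C=O
Why: Magnesium-mediated ortho-formylation of a phenol (Casnati–Skattebøl reaction): the magnesium phenoxide delivers formaldehyde only ortho to OH, the unhindered site para to OMe should be preferred over the site flanked by OMe, and a second formaldehyde accepts the hydride to give the aldehyde.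

Step 2
Reactants: 2 5-acetyl-2-hydroxy-4-methoxybenzaldehyde; 3 (2-methylprop-1-en-1-yl)boronic acid
Product: 6 encecalin (1-(7-methoxy-2,2-dimethyl-2H-chromen-6-yl)ethan-1-one), via Petasis allylic amine adduct 4 (not isolated), via vinyl ortho-quinone methide 5 (not isolated)
Conditions: Bn2NH (20 mol %), 1,4-dioxane, 90 °C
Reagents that add atoms: none
Why: Dibenzylamine condenses with the aldehyde to an iminium ion, the neighbouring phenoxide binds the boronic acid as a tetracoordinate boronate, and the 2-methylprop-1-enyl group migrates from boron to the iminium carbon to form C4–C3 (adduct 4). On heating, 4 expels dibenzylamine, helped by the ortho oxygen and the para OMe, to give the vinyl ortho-quinone methide 5, whose thermal oxa-6π electrocyclisation forms O1–C2 and leaves the C3=C4 double bond. The closest known reaction type is the amine-catalysed Petasis (borono-Mannich) condensation of salicylaldehydes with alkenylboronic acids to 2H-chromenes. The pyran ring closes by a disrotatory 6π electrocyclisation of a 1-oxatriene, formally a 6-endo attack of O1 on the CMe2 terminus. No stereocentre is formed, because C2 carries two methyl groups. The step needs chemoselectivity for the aldehyde over the acetyl ketone and regiocontrol of the alkenyl transfer; both should be secured by the free OH ortho to CHO, the only site that can hold the boronate next to an iminium ion, while the acetyl group is a poorly electrophilic vinylogous ester.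

Step 3
Reactants: 6 encecalin
Product: 7 (S)-encecalol ((1S)-1-(7-methoxy-2,2-dimethyl-2H-chromen-6-yl)ethan-1-ol)
Conditions: (R)-2-methyl-CBS-oxazaborolidine (10 mol %), catecholborane, toluene, −78 to −30 °C; then MeOH, 1 M NaOH
Reagents that add atoms: none
Why: Corey–Bakshi–Shibata reduction: the (R)-oxazaborolidine binds the ketone with the aryl group as the large substituent and delivers hydride to the Re face, which should give the (S)-carbinol, while catecholborane at low temperature should leave the chromene alkene alone and the basic work-up avoids ionisation of the electron-rich benzylic alcohol.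

Step 4
Reactants: 8 2-bromo-5-methylphenol
Product: 9 (2-bromo-5-methylphenoxy)tri(propan-2-yl)silane
Conditions: TIPSCl, imidazole, DMF, rt
Reagents that add atoms: triisopropylsilyl chloride, CC(C)[Si](Cl)(C(C)C)C(C)C
Why: Standard silylation of a phenol; the bulky triisopropylsilyl group is chosen because it should resist migration to the metalated ortho carbon, survive carbonate at 80 °C and fall to fluoride at the end.

Step 5
Reactants: 9 (2-bromo-5-methylphenoxy)tri(propan-2-yl)silane; 10 prop-2-yn-1-ol
Product: 13 (Z)-3-iodo-2-{4-methyl-2-[(triisopropylsilyl)oxy]phenyl}prop-2-en-1-ol, via aryl Grignard reagent 11 (not isolated), via cyclic vinylmagnesium alkoxide 12 (not isolated)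
Conditions: Mg, THF/Et2O, reflux; then 10 (0.4 equiv), CuI (10 mol %), rt to reflux; then I2, −20 °C to rt; aq. Na2S2O3
Reagents that add atoms: iodine, II
Why: Copper-catalysed anti-carbomagnesiation of a propargylic alkoxide: one equivalent of 11 deprotonates 10, a second adds its aryl group to C2 while magnesium ends at C3 inside the five-membered chelate 12, so iodinolysis with retention should place iodine cis to CH2OH and trans to the aryl ring.

Step 6
Reactants: 13 (Z)-3-iodo-2-{4-methyl-2-[(triisopropylsilyl)oxy]phenyl}prop-2-en-1-ol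
Product: 14 (Z)-{[3-iodo-2-{4-methyl-2-[(triisopropylsilyl)oxy]phenyl}prop-2-en-1-yl]oxy}tri(propan-2-yl)silane
Conditions: TIPSCl, imidazole, DMAP (cat.), CH2Cl2, rt
Reagents that add atoms: triisopropylsilyl chloride, CC(C)[Si](Cl)(C(C)C)C(C)C
Why: Standard silylation of a primary allylic alcohol, which removes the only competing O-nucleophile before the C–O coupling.

Step 7
Reactants: 7 (S)-encecalol; 14 the (Z)-vinyl iodide bis-silyl ether
Product: 15 6-[(1S)-1-{[(Z)-2-{4-methyl-2-[(triisopropylsilyl)oxy]phenyl}-3-[(triisopropylsilyl)oxy]prop-1-en-1-yl]oxy}ethyl]-7-methoxy-2,2-dimethyl-2H-chromene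
Conditions: CuI (10 mol %), 3,4,7,8-tetramethyl-1,10-phenanthroline (20 mol %), Cs2CO3, toluene, 80 °C
Reagents that add atoms: none
Why: Ullmann-type C(sp2)–O coupling catalysed by monovalent copper: the cesium alkoxide of 7 replaces iodide at the vinyl carbon with retention of the alkene geometry, and the stereocentre should stay intact because its C–O bond is never broken under these basic, non-ionising conditions.

Step 8
Reactants: 15 the bis-silyl ether of the target
Product: 16 2-[(Z)-3-hydroxy-1-{[(1S)-1-(7-methoxy-2,2-dimethyl-2H-chromen-6-yl)ethyl]oxy}prop-1-en-2-yl]-5-methylphenol (CNP0279099.1)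
Conditions: TBAF, THF, 0 °C to rt; water work-up
Reagents that add atoms: none
Why: Fluoride-induced cleavage of the aryl and the primary alkyl silyl ether under non-acidic conditions, which should spare the acid-labile enol ether, the ionisable benzylic ether and the chromene.

Compound list
1 | 1-(4-hydroxy-2-methoxyphenyl)ethan-1-one | COc1cc(O)ccc1C(C)=O | starting material
2 | 5-acetyl-2-hydroxy-4-methoxybenzaldehyde | COc1cc(O)c(C=O)cc1C(C)=O | intermediate
3 | (2-methylprop-1-en-1-yl)boronic acid | CC(C)=CB(O)O | starting material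
4 | 1-{5-[1-(dibenzylamino)-3-methylbut-2-en-1-yl]-4-hydroxy-2-methoxyphenyl}ethan-1-one (racemic, not isolated) | COc1cc(O)c(C(C=C(C)C)N(Cc2ccccc2)Cc2ccccc2)cc1C(C)=O | intermediate
5 | 4-acetyl-3-methoxy-6-(3-methylbut-2-en-1-ylidene)cyclohexa-2,4-dien-1-one (not isolated) | COC1=CC(=O)C(=CC=C(C)C)C=C1C(C)=O | intermediate
6 | encecalin, 1-(7-methoxy-2,2-dimethyl-2H-chromen-6-yl)ethan-1-one | COc1cc2c(cc1C(C)=O)C=CC(C)(C)O2 | intermediate
7 | (S)-encecalol, (1S)-1-(7-methoxy-2,2-dimethyl-2H-chromen-6-yl)ethan-1-ol | COc1cc2c(cc1[C@H](C)O)C=CC(C)(C)O2 | intermediate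
8 | 2-bromo-5-methylphenol | Cc1ccc(Br)c(O)c1 | starting material
9 | (2-bromo-5-methylphenoxy)tri(propan-2-yl)silane | Cc1ccc(Br)c(O[Si](C(C)C)(C(C)C)C(C)C)c1 | intermediate
10 | prop-2-yn-1-ol | C#CCO | starting material
11 | {4-methyl-2-[(triisopropylsilyl)oxy]phenyl}magnesium bromide (not isolated) | Cc1ccc([Mg]Br)c(O[Si](C(C)C)(C(C)C)C(C)C)c1 | intermediate
12 | 4-{4-methyl-2-[(triisopropylsilyl)oxy]phenyl}-2,5-dihydro-1,2-oxamagnesole (not isolated) | Cc1ccc(C2=C[Mg]OC2)c(O[Si](C(C)C)(C(C)C)C(C)C)c1 | intermediate
13 | (Z)-3-iodo-2-{4-methyl-2-[(triisopropylsilyl)oxy]phenyl}prop-2-en-1-ol | I/C=C(\CO)c1ccc(C)cc1O[Si](C(C)C)(C(C)C)C(C)C | intermediate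
14 | (Z)-{[3-iodo-2-{4-methyl-2-[(triisopropylsilyl)oxy]phenyl}prop-2-en-1-yl]oxy}tri(propan-2-yl)silane | I/C=C(\CO[Si](C(C)C)(C(C)C)C(C)C)c1ccc(C)cc1O[Si](C(C)C)(C(C)C)C(C)C | intermediate
15 | 6-[(1S)-1-{[(Z)-2-{4-methyl-2-[(triisopropylsilyl)oxy]phenyl}-3-[(triisopropylsilyl)oxy]prop-1-en-1-yl]oxy}ethyl]-7-methoxy-2,2-dimethyl-2H-chromene | COc1cc2c(cc1[C@H](C)O/C=C(\CO[Si](C(C)C)(C(C)C)C(C)C)c1ccc(C)cc1O[Si](C(C)C)(C(C)C)C(C)C)C=CC(C)(C)O2 | intermediate
16 | 2-[(Z)-3-hydroxy-1-{[(1S)-1-(7-methoxy-2,2-dimethyl-2H-chromen-6-yl)ethyl]oxy}prop-1-en-2-yl]-5-methylphenol | COc1cc2c(cc1[C@H](C)O/C=C(\CO)c1ccc(C)cc1O)C=CC(C)(C)O2 | target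

Total step count: 8.
Longest linear sequence: 5 steps (steps 4, 5, 6, 7, 8; the branch through steps 1, 2, 3, 7, 8 is equally long).

Steps most likely to fail

Step 2 (key step). The trisubstituted alkenyl group may migrate too slowly from boron to the iminium carbon, the boronic acid may protodeboronate on long heating, or the adduct may not release dibenzylamine, so that turnover stops. The fallback forms other bonds by known chemistry and sets out from 1. O-Alkylation with 3-chloro-3-methylbut-1-yne (CuCl2·2H2O cat., DBU, MeCN, 0 °C) should give 1-{2-methoxy-4-[(2-methylbut-3-yn-2-yl)oxy]phenyl}ethan-1-one F1. Heating F1 in N,N-diethylaniline at 180 °C (aromatic propargyl Claisen rearrangement to the ortho position para to OMe, then 1,5-hydrogen shift and oxa-6π closure) should come back to the route at 6.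

Step 7. C–O bond formation at copper may be outrun by reduction of the vinyl iodide or by dehydrogenation of the hindered secondary alkoxide, and the alkene geometry may erode on prolonged heating. The fallback builds the enol ether from an ynol ether and sets out from 7.
- KH and then trichloroethylene (THF, −50 °C to rt) should give 6-[(1S)-1-{[(E)-1,2-dichloroethenyl]oxy}ethyl]-7-methoxy-2,2-dimethyl-2H-chromene F2.
- n-BuLi (2.5 equiv, THF, −78 °C) should convert F2 into the lithium alkynyl ether, lithium 2-[(1S)-1-(7-methoxy-2,2-dimethyl-2H-chromen-6-yl)ethoxy]ethynide F3.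
- Trapping with paraformaldehyde should give 3-[(1S)-1-(7-methoxy-2,2-dimethyl-2H-chromen-6-yl)ethoxy]prop-2-yn-1-ol F4.
- TIPSCl/imidazole should give its triisopropylsilyl ether F5.
- Grignard reagent 11 and CuBr·SMe2 (THF, −40 °C) should give the arylcopper reagent {4-methyl-2-[(triisopropylsilyl)oxy]phenyl}copper F6.
- Syn-carbocupration of F5 with F6 (aryl to the carbon β to oxygen, copper to the α carbon) should give the α-cuprio enol ether F7. Its protonation with retention puts the aryl ring trans to the ether oxygen and comes back to the route at 15.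

Step 5. Silicon may migrate from oxygen to the metalated ortho carbon of the Grignard reagent, and anti-addition of the hindered ortho-substituted aryl group may be sluggish. The fallback changes the protecting-group plan to a small, chelating, non-migrating acetal and sets out from 8.
- MOMCl/iPr2NEt (CH2Cl2, 0 °C) should give 1-bromo-2-(methoxymethoxy)-4-methylbenzene F8.
- Mg (THF/Et2O) should give [2-(methoxymethoxy)-4-methylphenyl]magnesium bromide F9.
- CuI-catalysed addition to 10 should give the chelate 4-[2-(methoxymethoxy)-4-methylphenyl]-2,5-dihydro-1,2-oxamagnesole F10, and iodinolysis should give (Z)-3-iodo-2-[2-(methoxymethoxy)-4-methylphenyl]prop-2-en-1-ol F11.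
- HCl in MeOH at rt should remove the acetal to give 2-[(Z)-3-hydroxy-1-iodoprop-1-en-2-yl]-5-methylphenol F12.
- TIPSCl (2.5 equiv)/imidazole should silylate both hydroxyl groups and come back to the route at 14.

Further compounds
F1 | step 2 | 1-{2-methoxy-4-[(2-methylbut-3-yn-2-yl)oxy]phenyl}ethan-1-one | COc1cc(OC(C)(C)C#C)ccc1C(C)=O
F2 | step 7 | 6-[(1S)-1-{[(E)-1,2-dichloroethenyl]oxy}ethyl]-7-methoxy-2,2-dimethyl-2H-chromene | COc1cc2c(cc1[C@H](C)O/C(Cl)=C\Cl)C=CC(C)(C)O2
F3 | step 7 | lithium 2-[(1S)-1-(7-methoxy-2,2-dimethyl-2H-chromen-6-yl)ethoxy]ethynide | COc1cc2c(cc1[C@H](C)OC#C[Li])C=CC(C)(C)O2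
F4 | step 7 | 3-[(1S)-1-(7-methoxy-2,2-dimethyl-2H-chromen-6-yl)ethoxy]prop-2-yn-1-ol | COc1cc2c(cc1[C@H](C)OC#CCO)C=CC(C)(C)O2
F5 | step 7 | {[3-[(1S)-1-(7-methoxy-2,2-dimethyl-2H-chromen-6-yl)ethoxy]prop-2-yn-1-yl]oxy}tri(propan-2-yl)silane | COc1cc2c(cc1[C@H](C)OC#CCO[Si](C(C)C)(C(C)C)C(C)C)C=CC(C)(C)O2
F6 | step 7 | {4-methyl-2-[(triisopropylsilyl)oxy]phenyl}copper | Cc1ccc([Cu])c(O[Si](C(C)C)(C(C)C)C(C)C)c1
F7 | step 7 | α-cuprio enol ether from syn-carbocupration of F5 | COc1cc2c(cc1[C@H](C)O/C([Cu])=C(\CO[Si](C(C)C)(C(C)C)C(C)C)c1ccc(C)cc1O[Si](C(C)C)(C(C)C)C(C)C)C=CC(C)(C)O2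
F8 | step 5 | 1-bromo-2-(methoxymethoxy)-4-methylbenzene | COCOc1cc(C)ccc1Br
F9 | step 5 | [2-(methoxymethoxy)-4-methylphenyl]magnesium bromide | COCOc1cc(C)ccc1[Mg]Br
F10 | step 5 | 4-[2-(methoxymethoxy)-4-methylphenyl]-2,5-dihydro-1,2-oxamagnesole | COCOc1cc(C)ccc1C1=C[Mg]OC1
F11 | step 5 | (Z)-3-iodo-2-[2-(methoxymethoxy)-4-methylphenyl]prop-2-en-1-ol | I/C=C(\CO)c1ccc(C)cc1OCOC
F12 | step 5 | 2-[(Z)-3-hydroxy-1-iodoprop-1-en-2-yl]-5-methylphenol | I/C=C(\CO)c1ccc(C)cc1O
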